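**Retrosynthetic overview**
1. Target ⇐ bridged isoxazoline 19 (masked C1‑OH/C3=O aldol; N–O cleavage, desilylation) ⇐ 8‑hydroxy lactone 18 (isobutyrylation).
2. γ‑Lactone (formed second) ⇐ C6‑O‑tethered phosphonoacetate attacking C7 of a trans‑7,8‑epoxide (5‑exo, inversion), then HWE with CH2O for C13.
3. Key step: the 10‑membered carbocycle and the isoxazoline form together by intramolecular nitrile oxide–alkene cycloaddition (C2–C3 and C1–O bonds) of open‑chain nitro epoxy ester 14.
4. 14 ⇐ Sharpless epoxidation of E‑allylic alcohol 11 ⇐ asymmetric alkenylzinc addition of alkyne 8 (from (R)‑linalool: C1, C2, C7–C10, C14) to nitro aldehyde 3 (crotonaldehyde + MeNO2: C3–C6, C15).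
5. Ring order: isoxazoline + carbocycle (one operation), then the lactone.

Assumption: the target is made as the open 3‑keto‑1,10‑diol of the given SMILES (ring–chain tautomerism with the C10‑OH is ignored); germacranolide locants are used (C1 CHOH, C2 CH2, C3 C=O, C4 CHCH3, C5 CH2, C6 lactone O–CH, C7 ring‑fusion CH, C8 CH–O‑isobutyryl, C9 CH2, C10 C(CH3)OH, C11–C13 α‑methylene lactone carbons), target = (1S,4S,6R,7S,8R,10R).

**Step 1**
Reactants: 1 (E)-but-2-enal; 2 nitromethane
Product: 3 (3S)-3-methyl-4-nitrobutanal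
Conditions: (R)-α,α-diphenylprolinol TMS ether (10 mol %), PhCO2H (20 mol %), MeOH, rt
Reagents that add atoms: none
Why: Iminium‑ion organocatalytic Michael addition (Hayashi–Jørgensen type), in which the CPh2(OTMS) group of the (R)-catalyst blocks one face of the E‑iminium ion so that nitronate adds to the other face of C4, setting C4 as S.

**Step 2**
Reactants: 4 (R)-(−)-linalool
Product: 5 (3R)-3,7-dimethyl-3-(triethylsilyloxy)octa-1,6-diene
Conditions: TESOTf, 2,6-lutidine, CH2Cl2, −78 → 0 °C
Reagents that add atoms: triethylsilyl trifluoromethanesulfonate, CC[Si](CC)(CC)OS(=O)(=O)C(F)(F)F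
Why: Silyl triflate silylation of the hindered tertiary alcohol, which prevents lactol formation after ozonolysis and later serves as the stereodirecting allylic ether; C10 (R) comes unchanged from the chiral pool.

**Step 3**
Reactants: 5 (3R)-3,7-dimethyl-3-(triethylsilyloxy)octa-1,6-diene
Product: 6 (4R)-4-methyl-4-(triethylsilyloxy)hex-5-enal
Conditions: O3 (1.0 equiv, Sudan Red 7B end-point), CH2Cl2/MeOH, −78 °C; then Me2S, −78 °C → rt
Reagents that add atoms: ozone, [O-][O+]=O
Why: Chemoselective ozonolysis, because the electron‑rich trisubstituted alkene reacts far faster than the vinyl group on the quaternary carbon, so one equivalent of ozone cleaves only the former and no stereocentre is touched.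

**Step 4**
Reactants: 6 (4R)-4-methyl-4-(triethylsilyloxy)hex-5-enal
Product: 8 (3R)-3-methyl-3-(triethylsilyloxy)hex-1-en-5-yne, via enol nonaflate 7 (not isolated)
Conditions: n-C4F9SO2F, P2-Et phosphazene base, DMF, −20 °C → rt
Reagents that add atoms: none
Why: One‑pot carbonyl‑to‑alkyne dehydration, in which the aldehyde enolate is O‑sulfonylated to alkenyl nonaflate 7 and base‑induced E2 loss of nonaflate gives the terminal alkyne (held as its acetylide, so no allene forms); C10 is untouched.

**Step 5**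
Reactants: 8 (3R)-3-methyl-3-(triethylsilyloxy)hex-1-en-5-yne; 3 (3S)-3-methyl-4-nitrobutanal
Product: 11 (2S,4R,5E,8R)-2,8-dimethyl-1-nitro-8-(triethylsilyloxy)deca-5,9-dien-4-ol, via alkenylborane 9 (not isolated), via alkenylzinc 10 (not isolated)
Conditions: Cy2BH (from BH3·SMe2 + cyclohexene), toluene, 0 °C → rt; Me2Zn, −78 °C; (−)-MIB (5 mol %), then 3 (slow addition, 0.7 equiv), −20 → 0 °C; aq NH4Cl
Reagents that add atoms: none
Why: Alkyne hydroboration, B→Zn exchange and MIB‑catalysed asymmetric alkenylzinc addition (Oppolzer/Walsh type) deliver the (E)-alkenyl group to the Si face of the aldehyde, which sets C6 as R and the 7E alkene, the zinc reagent being kept in excess so that any zinc nitronate formed at C3 is simply re‑protonated on work‑up.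

**Step 6**
Reactants: 11 (2S,4R,5E,8R)-2,8-dimethyl-1-nitro-8-(triethylsilyloxy)deca-5,9-dien-4-ol
Product: 12 (2S,4R,5R,6R,8R)-5,6-epoxy-2,8-dimethyl-1-nitro-8-(triethylsilyloxy)dec-9-en-4-ol
Conditions: Ti(OiPr)4 (10 mol %), D-(−)-DIPT (12 mol %), t-BuOOH (1.2 equiv), 4 Å MS, CH2Cl2, −20 °C
Reagents that add atoms: tert-butyl hydroperoxide, CC(C)(C)OO
Why: Sharpless asymmetric epoxidation in the matched sense, since the (6R) secondary E‑allylic alcohol is the fast‑reacting type with D-(−)-tartrate and gives the erythro trans‑epoxide (7R,8R), which sets C8 (kept to the end) and C7 (inverted in step 9), while the silylated tertiary allylic alkene is inert and any 6S epimer is left behind.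

**Step 7**
Reactants: 12 (2S,4R,5R,6R,8R)-5,6-epoxy-2,8-dimethyl-1-nitro-8-(triethylsilyloxy)dec-9-en-4-ol; 13 2-(diethoxyphosphoryl)acetic acid
Product: 14 2-(diethoxyphosphoryl)acetate ester of 12
Conditions: DCC, DMAP (cat.), CH2Cl2, 0 °C → rt
Reagents that add atoms: none
Why: Steglich esterification of the secondary epoxy alcohol under neutral conditions attaches C11/C12 as a latent carbon nucleophile without touching the epoxide or nitro group; no stereocentre changes.

**Step 8**
Reactants: 14 2-(diethoxyphosphoryl)acetate ester of 12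
Product: 16 bridged isoxazoline macrocycle (10-membered carbocycle bearing the 7,8-epoxide and the 6-O-phosphonoacetate), via nitrile oxide 15 (not isolated)
Conditions: PhNCO (3 equiv), Et3N (0.3 equiv), toluene, 80 °C, syringe-pump addition of 14 over 12 h to 2 mM
Reagents that add atoms: none
Why: Mukaiyama–Hoshino dehydration gives nitrile oxide 15, which at high dilution adds to the only alkene (C1=C2) with the normal regiochemistry (C3–C2 and O–C1 bonds) in an intramolecular nitrile oxide–alkene cycloaddition that closes the 10‑membered carbocycle and the isoxazoline together, C1 being set S by the Houk–Jäger inside‑alkoxy arrangement at C10 (OTES inside, ring chain C9 anti, CH3 outside).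

**Step 9**
Reactants: 16 bridged isoxazoline macrocycle
Product: 18 8-hydroxy α-methylene lactone isoxazoline, via phosphonolactone 17 (not isolated)
Conditions: LiHMDS (1.05 equiv), THF, −78 → 45 °C; then (CH2O)n, 45 °C; aq NH4Cl
Reagents that add atoms: formaldehyde (as paraformaldehyde), C=O
Why: Proposed new method: the lithium phosphonoacetate carbanion opens the epoxide at C7 in a 5‑exo‑tet SN2 step (inversion at C7, C8–O retained, giving the trans‑fused lactone and free 8‑OH) and the resulting α‑phosphono lactone anion 17 is methylenated by formaldehyde (Horner–Wadsworth–Emmons), the closest known reactions being the intermolecular opening of epoxides by phosphonoacetate anions to α‑phosphono‑γ‑lactones followed by HWE methylenation and Stork‑type exo‑selective epoxide cyclisations of stabilised carbanions.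

**Step 10**
Reactants: 18 8-hydroxy α-methylene lactone isoxazoline
Product: 19 8-O-isobutyryl α-methylene lactone isoxazoline
Conditions: (i-PrCO)2O, Et3N, DMAP (cat.), CH2Cl2, 0 °C → rt
Reagents that add atoms: isobutyric anhydride, CC(C)C(=O)OC(=O)C(C)C
Why: DMAP‑catalysed acylation of the only free hydroxyl (secondary C8–OH, C10–O being silylated) with retention of configuration.

**Step 11**
Reactants: 19 8-O-isobutyryl α-methylene lactone isoxazoline
Product: 21 target (1S,4S,6R,7S,8R,10R)-1,10-dihydroxy-8-isobutyryloxy-3-oxogermacr-11(13)-en-12,6-olide, via silyl ether 20 (not isolated)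
Conditions: Mo(CO)6, MeCN/H2O (15:1), 80 °C; then 48% aq HF, MeCN, 0 °C → rt
Reagents that add atoms: water, O
Why: Mo(CO)6 reductively cleaves the isoxazoline N–O bond and the β‑hydroxy imine hydrolyses in the wet solvent to the C3 ketone (isoxazoline as masked aldol, exocyclic alkene and ester tolerated, no base to epimerise C4), after which aqueous HF removes the tertiary TES ether.

**Compound list**
1 | (E)-but-2-enal (crotonaldehyde) | C/C=C/C=O | starting material
2 | nitromethane | C[N+](=O)[O-] | starting material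
3 | (3S)-3-methyl-4-nitrobutanal (C3–C6, C15) | O=CC[C@H](C)C[N+](=O)[O-] | intermediate
4 | (R)-(−)-linalool, (3R)-3,7-dimethylocta-1,6-dien-3-ol | C=C[C@](C)(O)CCC=C(C)C | starting material
5 | (3R)-3,7-dimethyl-3-(triethylsilyloxy)octa-1,6-diene | C=C[C@](C)(O[Si](CC)(CC)CC)CCC=C(C)C | intermediate
6 | (4R)-4-methyl-4-(triethylsilyloxy)hex-5-enal | C=C[C@](C)(O[Si](CC)(CC)CC)CCC=O | intermediate
7 | (4R)-4-methyl-4-(triethylsilyloxy)hexa-1,5-dien-1-yl nonafluorobutane-1-sulfonate, E/Z mixture at C1=C2 | C=C[C@](C)(O[Si](CC)(CC)CC)CC=COS(=O)(=O)C(F)(F)C(F)(F)C(F)(F)C(F)(F)F | intermediate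
8 | (3R)-3-methyl-3-(triethylsilyloxy)hex-1-en-5-yne | C=C[C@](C)(O[Si](CC)(CC)CC)CC#C | intermediate
9 | dicyclohexyl[(1E,4R)-4-methyl-4-(triethylsilyloxy)hexa-1,5-dien-1-yl]borane | C=C[C@](C)(O[Si](CC)(CC)CC)C/C=C/B(C1CCCCC1)C1CCCCC1 | intermediate
10 | methyl[(1E,4R)-4-methyl-4-(triethylsilyloxy)hexa-1,5-dien-1-yl]zinc | C=C[C@](C)(O[Si](CC)(CC)CC)C/C=C/[Zn]C | intermediate
11 | (2S,4R,5E,8R)-2,8-dimethyl-1-nitro-8-(triethylsilyloxy)deca-5,9-dien-4-ol; germacrane locants (4S,6R,7E,10R) | O[C@@H](/C=C/C[C@@](C)(O[Si](CC)(CC)CC)C=C)C[C@H](C)C[N+](=O)[O-] | intermediate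
12 | (2S,4R,5R,6R,8R)-5,6-epoxy-2,8-dimethyl-1-nitro-8-(triethylsilyloxy)dec-9-en-4-ol; trans-epoxide erythro to the carbinol; germacrane locants (4S,6R,7R,8R,10R) | O[C@@H]([C@H]1O[C@@H]1C[C@@](C)(O[Si](CC)(CC)CC)C=C)C[C@H](C)C[N+](=O)[O-] | intermediate
13 | 2-(diethoxyphosphoryl)acetic acid | CCOP(=O)(OCC)CC(=O)O | starting material
14 | 2-(diethoxyphosphoryl)acetate of 12 at the C6 hydroxyl, all stereocentres as in 12 | CCOP(=O)(OCC)CC(=O)O[C@@H]([C@H]1O[C@@H]1C[C@@](C)(O[Si](CC)(CC)CC)C=C)C[C@H](C)C[N+](=O)[O-] | intermediate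
15 | nitrile oxide of 14 (C3 as C≡N+–O−), stereocentres as in 12 | CCOP(=O)(OCC)CC(=O)O[C@@H]([C@H]1O[C@@H]1C[C@@](C)(O[Si](CC)(CC)CC)C=C)C[C@H](C)C#[N+][O-] | intermediate
16 | bridged isoxazoline: carbocycle C1–C10 with C3=N–O–C1 (C2 = isoxazoline CH2), trans-7,8-epoxide, 6-O-(diethoxyphosphoryl)acetate, 4-methyl, 10-methyl-10-OTES; (1S,4S,6R,7S,8R,10R) | CCOP(=O)(OCC)CC(=O)O[C@@H]1C[C@H](C)C2=NO[C@@H](C2)[C@](C)(O[Si](CC)(CC)CC)C[C@H]3O[C@H]13 | intermediate
17 | 11-(diethoxyphosphoryl) 12,6-lactone with free 8-OH on the isoxazoline carbocycle (present as its lithium enolate; C11 epimers); (1S,4S,6R,7R,8R,10R) | CCOP(=O)(OCC)C1C(=O)O[C@@H]2C[C@H](C)C3=NO[C@@H](C3)[C@](C)(O[Si](CC)(CC)CC)C[C@@H](O)[C@@H]12 | intermediate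
18 | α-methylene 12,6-lactone with free 8-OH, isoxazoline across C1/C3, 10-OTES; (1S,4S,6R,7R,8R,10R) | C=C1C(=O)O[C@@H]2C[C@H](C)C3=NO[C@@H](C3)[C@](C)(O[Si](CC)(CC)CC)C[C@@H](O)[C@@H]12 | intermediate
19 | 8-O-isobutyrate of 18; (1S,4S,6R,7S,8R,10R) | C=C1C(=O)O[C@@H]2C[C@H](C)C3=NO[C@@H](C3)[C@](C)(O[Si](CC)(CC)CC)C[C@@H](OC(=O)C(C)C)[C@@H]12 | intermediate
20 | 10-O-triethylsilyl ether of the target; (1S,4S,6R,7S,8R,10R) | C=C1C(=O)O[C@@H]2C[C@H](C)C(=O)C[C@H](O)[C@](C)(O[Si](CC)(CC)CC)C[C@@H](OC(=O)C(C)C)[C@@H]12 | intermediate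
21 | CNP0180091.1, (1S,4S,6R,7S,8R,10R)-1,10-dihydroxy-8-isobutyryloxy-3-oxogermacr-11(13)-en-12,6-olide | C=C1C(=O)O[C@@H]2C[C@H](C)C(=O)C[C@H](O)[C@](C)(O)C[C@@H](OC(=O)C(C)C)[C@@H]12 | target

**Totals**
Total steps: 11. Longest linear sequence: 10 (steps 2–11, from (R)-linalool).

**Three steps most likely to fail, each with a fallback**

Step 8 (10‑membered ring closure by the nitrile oxide; furoxan dimers and oligomers compete, and C1 facial control is untested). The fallback sets out from 14 and comes back at 16. The nitro group is silylated (TMSCl, Et3N, toluene) to the trimethylsilyl nitronate F4, a dipole that cannot dimerise and so can be heated at 80–110 °C and 5 mM for as long as needed. Intramolecular silyl nitronate–alkene cycloaddition then gives the N-(trimethylsilyloxy)isoxazolidine macrocycle F5, again closing both rings in one operation. Catalytic TsOH eliminates trimethylsilanol to give isoxazoline 16.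

Step 9 (5‑exo epoxide opening inside the macrocycle may be conformationally blocked). The fallback sets out from 14 and comes back at 19, building the lactone on the open chain before the macrocyclisation. LiHMDS (2.1 equiv, nitronate/phosphonate dianion, THF, −78 → 40 °C, AcOH quench) gives the open-chain hydroxy phosphonolactone F6. Isobutyric anhydride/DMAP gives its 8-O-isobutyrate F7. PhNCO/Et3N at high dilution generates nitrile oxide F8, which cyclises on the lactone‑templated chain to the macrocyclic isoxazoline phosphonolactone F9. K2CO3/aq HCHO (HWE) then gives 19.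

Step 5 (the acidic CH2NO2 group may quench the alkenylzinc or trigger Henry side reactions). The fallback sets out from 3 and comes back at 11, replacing the carbonyl addition by an acylation and a catalyst‑controlled reduction. Pinnick oxidation of 3 (NaClO2, NaH2PO4, 2-methyl-2-butene) gives (3S)-3-methyl-4-nitrobutanoic acid F1. Oxalyl chloride/cat. DMF gives (3S)-3-methyl-4-nitrobutanoyl chloride F2. Pd(PPh3)4‑catalysed acylation of alkenylzinc 10 (made from 8 as in step 5) at −20 °C, where no zinc alkoxide is formed, gives the (E)-enone F3. (S)-Me-CBS/catecholborane in toluene at −78 °C reduces it to the (6R)-allylic alcohol 11.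

**Further compounds**
F1 | step 5 | (3S)-3-methyl-4-nitrobutanoic acid | OC(=O)C[C@H](C)C[N+](=O)[O-]
F2 | step 5 | (3S)-3-methyl-4-nitrobutanoyl chloride | ClC(=O)C[C@H](C)C[N+](=O)[O-]
F3 | step 5 | (2S,5E,8R)-2,8-dimethyl-1-nitro-8-(triethylsilyloxy)deca-5,9-dien-4-one | O=C(/C=C/C[C@@](C)(O[Si](CC)(CC)CC)C=C)C[C@H](C)C[N+](=O)[O-]
F4 | step 8 | trimethylsilyl nitronate of 14 (stereocentres as in 14) | CCOP(=O)(OCC)CC(=O)O[C@@H]([C@H]1O[C@@H]1C[C@@](C)(O[Si](CC)(CC)CC)C=C)C[C@H](C)C=[N+]([O-])O[Si](C)(C)C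
F5 | step 8 | N-(trimethylsilyloxy)isoxazolidine macrocycle (as 16 but C3 sp3, N–OTMS; C3 epimers) | CCOP(=O)(OCC)CC(=O)O[C@@H]1C[C@H](C)C2N(O[Si](C)(C)C)O[C@@H](C2)[C@](C)(O[Si](CC)(CC)CC)C[C@H]3O[C@H]13
F6 | step 9 | open-chain 11-(diethoxyphosphoryl) 12,6-lactone with free 8-OH and C3 nitro group (C11 epimers) | CCOP(=O)(OCC)C1C(=O)O[C@H](C[C@H](C)C[N+](=O)[O-])[C@H]1[C@H](O)C[C@@](C)(O[Si](CC)(CC)CC)C=C
F7 | step 9 | 8-O-isobutyrate of F6 | CCOP(=O)(OCC)C1C(=O)O[C@H](C[C@H](C)C[N+](=O)[O-])[C@H]1[C@H](OC(=O)C(C)C)C[C@@](C)(O[Si](CC)(CC)CC)C=C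
F8 | step 9 | nitrile oxide of F7 | CCOP(=O)(OCC)C1C(=O)O[C@H](C[C@H](C)C#[N+][O-])[C@H]1[C@H](OC(=O)C(C)C)C[C@@](C)(O[Si](CC)(CC)CC)C=C
F9 | step 9 | macrocyclic isoxazoline 11-(diethoxyphosphoryl) lactone 8-O-isobutyrate (as 19 with CH–P(O)(OEt)2 in place of C=CH2) | CCOP(=O)(OCC)C1C(=O)O[C@@H]2C[C@H](C)C3=NO[C@@H](C3)[C@](C)(O[Si](CC)(CC)CC)C[C@@H](OC(=O)C(C)C)[C@@H]12
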